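(The data were generated by integration for substances that don't exist; scatter was added.)

A millimolar of target costs, as I count it, a millimolar of partner, so I reckon these flasks in millimolar and not in percent.

| flask | substrate | partner | capture agent | temperature | remark | time |
|---|---|---|---|---|---|---|
| ochre | 0.010 M | 8 mM | 3 mM | 75 °C | run made earlier |  |
| green | 0.010 M | 8 mM | 1.5 mM | 86 °C | run made earlier |  |
| grey | 0.010 M | 8 mM | 2.2 mM | 75 °C | run made earlier |  |
| amber | 0.020 M | 8 mM | 3 mM | 86 °C | run made earlier |  |
| theta | 0.010 M | 8.00 mM (fed, over 12 min) | 3.00 mM |  | the addition at 60 °C, then warmed to 80 °C; the feed brings no volume worth counting | 30 min |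
| epsilon | 0.010 M | 8.00 mM (fed, over 12 min) | 3.00 mM | 80 °C | all else is in the flask from the start; the feed brings no volume worth counting | 30 min |
| zeta | 0.010 M | 8.00 mM (in portions, 5, over 12 min) | 3.00 mM | 80 °C | first portion at the start, last at 12 min | 30 min |
| delta | 0.010 M | 8.00 mM | 3.00 mM | 80 °C | everything together at the start | 30 min |

| run | time / min | target / % | homo product / % | substrate / % |
|---|---|---|---|---|
| ochre | 1.33 | 0.2 | 0.1 | 97.3 |
| ochre | 3.00 | 0.4 | 0 | 94.2 |
| ochre | 8.00 | 2.2 | 0 | 86.0 |
| ochre | 20.0 | 10.1 | 1.9 | 68.9 |
| green | 8.00 | 9.9 | 3.5 | 61.9 |
| green | 15.0 | 22.1 | 9.0 | 40.3 |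
| green | 25.0 | 34.6 | 16.4 | 22.7 |
| green | 30.0 | 39.9 | 19.7 | 16.2 |
| grey | 4.00 | 0.4 | 0.2 | 93.1 |
| grey | 10.0 | 3.3 | 0.5 | 83.4 |
| grey | 20.0 | 9.5 | 2.6 | 69.3 |
| grey | 30.0 | 16.3 | 5.3 | 57.6 |
| amber | 8.00 | 9.1 | 5.5 | 61.6 |
| amber | 15.0 | 17.9 | 14.6 | 40.0 |
| amber | 25.0 | 25.6 | 26.5 | 22.2 |
| amber | 30.0 | 27.5 | 30.7 | 15.8 |

(readings scatter by 0.3 percentage points)

- percentages count the substrate that a species holds: one homo product counts as two

1. the flask that comes out highest in share of target in target plus homo product, or "all alike" when all lie within 1.5 percentage points (theta / epsilon / zeta / delta / all alike)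
2. share of target in target plus homo product at the end, theta
3. share of target in target plus homo product at the end, epsilon
4. share of target in target plus homo product at the end, zeta
5. share of target in target plus homo product at the end, delta

At the bench I would call partner the excess reagent, hold [partner] constant (pseudo-first-order) and let the share follow [unseen intermediate]. That is honest early on. But the charge ratio [partner]/[substrate] is 0.800, below one, so partner is no excess reagent, and at 30.0 min the green run has made target equal to half of the partner charge.

So [partner] stays in the reckoning. Homo product takes two unseen intermediates and target takes one with a partner, so the percent gained as homo product over the percent gained as target should run with [unseen intermediate]/[partner]. Over the last interval the green run gains 0.623, with 2.42 mM missing and 4.01 mM of partner left. Amber gains 2.21, with 5.20 mM and 2.50 mM. Their mean, 1.05, is my split constant: gain ratio times [partner] over [unseen intermediate], a reading with the scatter of small gains.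

At the forecast's 0.032/min, delta ends near green at 15.0 min. There the constant gives a running share of 65.9 %, while green's gathered share is 71.1 %, and that is my figure for delta. Epsilon and zeta both average half the partner charge over 12 min, so I put them together below delta. Theta I put above it.

The forecast reads 81 % for theta, 74.5 % for epsilon, 75.5 % for zeta and 77 % for delta, higher than my delta, and says: “Feeding partner starves the early period, so the intermediate runs higher”.

The flasks give 75.9 % for theta, 69.7 % for epsilon, 69.4 % for zeta and 72.8 % for delta, so theta is highest, as forecast.

    target → over-reaction product (k = 4.30 × 10⁻⁵ /min, Ea = 129 kJ/mol)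
    open intermediate + capture agent → trapped intermediate (k = 3.90 /M/min, Ea = 73.0 kJ/mol)
    2 open intermediate → homo product (k = 4.80 /M/min, Ea = 50.0 kJ/mol)
    substrate → open intermediate (k = 0.0320 /min, Ea = 112 kJ/mol)
    partner + open intermediate → target (k = 7.50 /M/min, Ea = 59.0 kJ/mol)
    (constants at 80 °C)

My missing material was open and trapped intermediate together, so I count both here. In theta at 30.0 min, the two stand at 2.47 mM against partner at 6.39 mM, so the split constant gives a split of 0.405 and a running share of 71.2 %. The neighbour of theta charged with 0.0060 M of substrate holds 1.53 mM of the two against 6.97 mM of partner, a smaller split of 0.230, a running share of 81.3 %, and a share at the end of 84.2 %.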